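The dimethylpyran ring fused to ring B is disconnected last. Its C4'–CH and O3'–CMe2 bonds are made in one operation by formal [3+3] chromenylation of a free phenol with a prenal equivalent. The sequence is ortho C–C bond formation, loss of ethanol to an ortho-quinone methide, then oxa-6π electrocyclisation. The precursor is unprotected 3,5,7,3'-tetrahydroxy-6,8-diprenylflavone, built from diprenylated phloroacetophenone by Claisen–Schmidt and Algar–Flynn–Oyamada reactions. The step exploits the substitution pattern. Every carbon ortho to O5 and O7 of ring A (C4a, C6, C8) and both carbons of the enol C2=C3 are substituted, so only O3' of ring B has free ortho CH groups. C2' is shielded by ring C, leaving C4'.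

Key step: step 6

Remark: flavone numbering is used (ring A = C5–C8, ring C = O1–C4, ring B = primed atoms), prenyl = 3-methylbut-2-enyl, MOM = methoxymethyl, and prenal diethyl acetal 10 is taken as a catalogue chemical.

Step 1
Reactants: 1 phloroacetophenone (2,4,6-trihydroxyacetophenone); 2 prenyl bromide (1-bromo-3-methylbut-2-ene)
Product: 3 diprenylphloroacetophenone [1-(2,4,6-trihydroxy-3,5-diprenylphenyl)ethanone]
Conditions: 2 (2.1 equiv), KOH (2.1 equiv), H2O, 0 °C to rt
Reagents that add atoms: prenyl bromide 2, CC(C)=CCBr
Why: Phenolate C-alkylation (nuclear prenylation of an acylphloroglucinol), in which water solvates the phenolate oxygens so that the ambident anion should react at its only two free ring carbons, C3 and C5.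

Step 2
Reactants: 3 diprenylphloroacetophenone
Product: 4 bis-MOM ketone [1-(2-hydroxy-4,6-bis(methoxymethoxy)-3,5-diprenylphenyl)ethanone]
Conditions: MOMCl (2.2 equiv), K2CO3, acetone, reflux
Reagents that add atoms: chloromethyl methyl ether (MOMCl), COCCl
Why: Williamson-type O-alkylation in which the 4-hydroxyl and one of the two equivalent ortho hydroxyls react, while the last hydroxyl is held back by its hydrogen bond to the acetyl carbonyl.

Step 3
Reactants: 4 bis-MOM ketone; 5 3-hydroxybenzaldehyde
Product: 6 chalcone [(E)-3,2'-dihydroxy-4',6'-bis(methoxymethoxy)-3',5'-diprenylchalcone]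
Conditions: KOH (excess), EtOH–H2O, rt
Reagents that add atoms: none
Why: Claisen–Schmidt condensation (aldol addition, then E1cB dehydration to the thermodynamic E-enone) of the methyl ketone enolate with a non-enolisable aldehyde whose meta-phenoxide is not conjugated with the formyl group.

Step 4
Reactants: 6 chalcone
Product: 8 bis-MOM flavonol [3-hydroxy-2-(3-hydroxyphenyl)-5,7-bis(methoxymethoxy)-6,8-diprenyl-4H-chromen-4-one], via trans-dihydroflavonol 7 (not isolated)
Conditions: 30% H2O2, NaOH (aq), MeOH, 0 °C to rt
Reagents that add atoms: hydrogen peroxide, OO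
Why: Algar–Flynn–Oyamada reaction, in which the 2'-phenoxide closes ring C at the β-carbon, alkaline H2O2 hydroxylates the α-carbon to give trans-dihydroflavonol 7 and excess peroxide dehydrogenates 7 to the flavonol (erasing both transient stereocentres), while this nucleophilic oxidant leaves the electron-rich prenyl alkenes untouched.

Step 5
Reactants: 8 bis-MOM flavonol
Product: 9 tetraol flavonol [3,5,7-trihydroxy-2-(3-hydroxyphenyl)-6,8-diprenyl-4H-chromen-4-one]
Conditions: 3 M HCl (aq), MeOH, 50 °C
Reagents that add atoms: none
Why: Acid-catalysed transacetalisation (standard MOM cleavage) hands both CH2OMe groups to methanol, and dilute acid at moderate temperature should spare the ortho-prenylphenol units from chroman closure.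

Step 6
Reactants: 9 tetraol flavonol; 10 prenal diethyl acetal (1,1-diethoxy-3-methylbut-2-ene)
Product: 13 target, via benzylic ethyl ether 11 (not isolated), via ortho-quinone methide 12 (not isolated)
Conditions: 10 (3 equiv), 3-picoline (0.5 equiv), p-xylene, 140 °C, under argon, EtOH distilled off; aq. citric acid work-up
Reagents that add atoms: prenal diethyl acetal 10, CCOC(OCC)C=C(C)C
Why: In the phenol/3-picoline buffer acetal 10 ionises to the 1-ethoxy-3-methylallyl cation, which O3'–H of ring B takes up and hands on to the ortho carbon C4' (direct ortho attack or [3,3] shift of the tertiary aryl ether), so that benzylic ether 11 carries the new C4'–CH bond. Thermal loss of ethanol from 11 gives ortho-quinone methide 12, and its O3'=C3'–C4'=CH–CH=CMe2 array closes the pyran ring by a thermally allowed disrotatory oxa-6π electrocyclisation that makes the O3'–CMe2 bond and restores the aromaticity of ring B. The closest known reaction type is the amine-buffered thermal chromenylation of phenols, electron-poor ones included, with prenal or its acetals (formal [3+3] annulation). No stereocentre is left to control, because the carbinol carbon of 11 becomes planar in 12 and the new quaternary carbon bears two methyl groups. The chemoselectivity needed among four hydroxyl groups comes from the substitution pattern: O5 and O7 have only substituted ortho carbons (C4a, C6, C8) and O3 sits on the fully substituted C2=C3 bond, so their exchange with 10 is reversible and cannot reach a quinone methide. The regioselectivity needed between C2' and C4' comes from ring C, whose O1 and 3-hydroxyl flank C2' and would clash with an alkylidene there, whereas C4' is open.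

Compound list
1 | phloroacetophenone (2,4,6-trihydroxyacetophenone) | CC(=O)c1c(O)cc(O)cc1O | starting material
2 | prenyl bromide (1-bromo-3-methylbut-2-ene) | CC(C)=CCBr | starting material
3 | 1-(2,4,6-trihydroxy-3,5-diprenylphenyl)ethanone | CC(=O)c1c(O)c(CC=C(C)C)c(O)c(CC=C(C)C)c1O | intermediate
4 | 1-(2-hydroxy-4,6-bis(methoxymethoxy)-3,5-diprenylphenyl)ethanone | CC(=O)c1c(O)c(CC=C(C)C)c(OCOC)c(CC=C(C)C)c1OCOC | intermediate
5 | 3-hydroxybenzaldehyde | O=Cc1cccc(O)c1 | starting material
6 | (E)-3,2'-dihydroxy-4',6'-bis(methoxymethoxy)-3',5'-diprenylchalcone | O=C(/C=C/c1cccc(O)c1)c1c(O)c(CC=C(C)C)c(OCOC)c(CC=C(C)C)c1OCOC | intermediate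
7 | (2R*,3R*)-3-hydroxy-2-(3-hydroxyphenyl)-5,7-bis(methoxymethoxy)-6,8-diprenylchroman-4-one (racemic trans-dihydroflavonol, one enantiomer drawn, not isolated) | Oc1cccc([C@@H]2[C@@H](O)C(=O)c3c(OCOC)c(CC=C(C)C)c(OCOC)c(CC=C(C)C)c3O2)c1 | intermediate
8 | 3-hydroxy-2-(3-hydroxyphenyl)-5,7-bis(methoxymethoxy)-6,8-diprenyl-4H-chromen-4-one | O=c1c(O)c(-c2cccc(O)c2)oc2c(CC=C(C)C)c(OCOC)c(CC=C(C)C)c(OCOC)c12 | intermediate
9 | 3,5,7-trihydroxy-2-(3-hydroxyphenyl)-6,8-diprenyl-4H-chromen-4-one | O=c1c(O)c(-c2cccc(O)c2)oc2c(CC=C(C)C)c(O)c(CC=C(C)C)c(O)c12 | intermediate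
10 | 1,1-diethoxy-3-methylbut-2-ene (prenal diethyl acetal) | CCOC(OCC)C=C(C)C | starting material
11 | 9 carrying a 1-ethoxy-3-methylbut-2-enyl group at C4' (racemic benzylic ethyl ether, not isolated) | CCOC(C=C(C)C)c1ccc(cc1O)-c1oc2c(CC=C(C)C)c(O)c(CC=C(C)C)c(O)c2c(=O)c1O | intermediate
12 | ortho-quinone methide: ring B as the 3'-oxo-4'-(3-methylbut-2-enylidene)cyclohexadiene, exocyclic alkene Z (vinyl group on the carbonyl side), not isolated | CC(C)=C/C=C1/C=CC(c2oc3c(CC=C(C)C)c(O)c(CC=C(C)C)c(O)c3c(=O)c2O)=CC1=O | intermediate
13 | target | CC(C)=CCc1c(O)c(CC=C(C)C)c2oc(-c3ccc4c(c3)OC(C)(C)C=C4)c(O)c(=O)c2c1O | target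

Total step count: 6. Longest linear sequence: 6 steps (1 → 3 → 4 → 6 → 8 → 9 → 13).

Steps most likely to fail

Step 6. Three things may go wrong:
- Ortho C–C bond formation may be sluggish, because the reacting carbon of ring B is conjugated with the chromone acceptor.
- Part of the material may close at C2'.
- The ring A hydroxyls may tie up the acetal.

The fallback builds the pyran ring first, on an activated phenol whose second hydroxyl fixes the regiochemistry and is later traded for carbon. It sets out from 4 and comes back to the route at 13. The partner aldehyde is made separately from commercial resorcinol and prenal. Resorcinol and prenal are condensed (pyridine, 140 °C) to 2,2-dimethyl-2H-chromen-7-ol F1. Tf2O/pyridine gives 2,2-dimethyl-2H-chromen-7-yl triflate F2. Reductive carbonylation (Pd(OAc)2, dppp, CO, Et3SiH, Et3N, DMF) gives 2,2-dimethyl-2H-chromene-7-carbaldehyde F3. Claisen–Schmidt condensation of F3 with 4 gives the chromenyl chalcone F4, alkaline H2O2 gives the target's 5,7-bis-MOM ether F5, and HCl/MeOH releases 13.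

Step 4. The 6'-alkoxy group twists the enone, which may favour five-membered closure of the 2'-phenoxide at the α-carbon over six-membered closure at the β-carbon. The fallback removes the free phenoxide from the oxidation and closes ring C under acid, where the benzylic carbon is attacked. It sets out from 3 and comes back at 9. Exhaustive protection (MOMCl, NaH, DMF) gives the tris-MOM ketone F6. Claisen–Schmidt condensation with 5 gives the tris-MOM chalcone F7. Weitz–Scheffer epoxidation (H2O2, NaOH, MeOH) gives the racemic trans-epoxychalcone F8. HCl/MeOH strips the MOM groups, and the freed phenol opens the protonated epoxide at the benzylic carbon with inversion to give the racemic trans-dihydroflavonol tetraol F9. Aerobic dehydrogenation in hot aqueous-ethanolic NaHSO3 (the classical dihydroflavonol-to-flavonol conversion) then delivers 9.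

Step 1. O-alkylation, incomplete alkylation and geminal (dearomatising) alkylation at an already prenylated carbon may all compete. The fallback accepts O-alkylation and moves the groups afterwards. It sets out from 1 (with 2) and comes back at 3. K2CO3 in refluxing acetone gives 2-hydroxy-4,6-bis(prenyloxy)acetophenone F10. A Bi(OTf)3-catalysed [1,3] O-to-C prenyl shift (CH2Cl2, rt) then places one prenyl group on each of the only two free ring carbons to give 3.

Further compounds
F1 | step 6 | 2,2-dimethyl-2H-chromen-7-ol | CC1(C)C=Cc2ccc(O)cc2O1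
F2 | step 6 | 2,2-dimethyl-2H-chromen-7-yl triflate | CC1(C)C=Cc2ccc(OS(=O)(=O)C(F)(F)F)cc2O1
F3 | step 6 | 2,2-dimethyl-2H-chromene-7-carbaldehyde | CC1(C)C=Cc2ccc(C=O)cc2O1
F4 | step 6 | chromenyl chalcone | O=C(/C=C/c1ccc2c(c1)OC(C)(C)C=C2)c1c(O)c(CC=C(C)C)c(OCOC)c(CC=C(C)C)c1OCOC
F5 | step 6 | 5,7-bis-MOM ether of the target | O=c1c(O)c(-c2ccc3c(c2)OC(C)(C)C=C3)oc2c(CC=C(C)C)c(OCOC)c(CC=C(C)C)c(OCOC)c12
F6 | step 4 | tris-MOM ketone | CC(=O)c1c(OCOC)c(CC=C(C)C)c(OCOC)c(CC=C(C)C)c1OCOC
F7 | step 4 | tris-MOM chalcone | O=C(/C=C/c1cccc(O)c1)c1c(OCOC)c(CC=C(C)C)c(OCOC)c(CC=C(C)C)c1OCOC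
F8 | step 4 | racemic trans-epoxychalcone (one enantiomer drawn) | O=C([C@@H]1O[C@H]1c1cccc(O)c1)c1c(OCOC)c(CC=C(C)C)c(OCOC)c(CC=C(C)C)c1OCOC
F9 | step 4 | racemic trans-dihydroflavonol tetraol (one enantiomer drawn) | Oc1cccc([C@@H]2[C@@H](O)C(=O)c3c(O)c(CC=C(C)C)c(O)c(CC=C(C)C)c3O2)c1
F10 | step 1 | 2-hydroxy-4,6-bis(prenyloxy)acetophenone | CC(=O)c1c(O)cc(OCC=C(C)C)cc1OCC=C(C)C
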